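Lignan numbering is used throughout: aryl C1–C6 (ring A), C7, C8, C8', C7' (ring B chain), C1'–C6' (ring C, spiro atom C1', carbonyl C4').

## Analysis of the target

The target joins three rings. Ring A is a pentasubstituted arene with methoxy groups on C3, C4 and C5 and a hydrogen on C6. Ring B is a seven-membered carbocycle (aryl C1, C7, C8, C8', C7', C1', aryl C2). Ring C is a 2,6-dimethoxycyclohexa-2,5-dienone (carbonyl C4', methoxy groups on C3' and C5') that shares C1' with ring B.

Ring B carries three contiguous stereocentres: C7 (R, benzylic, acetoxy), C8 (S, methyl) and C8' (R, methyl). In the extended chain aryl C1–C7–C8–C8'–C7' the oxygen and both methyl groups lie on the same side (7,8-syn and 8,8'-syn), so the two methyl groups are trans on the ring.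

C1' is quaternary, benzylic and wedged between the C3 methoxy group and ring B. It is not a stereocentre, because its two ring C branches (C2'=C3' and C6'=C5') are identical.

The sensitive groups are:
- the cross-conjugated dienone (strong acid can cause dienone–phenol rearrangement, one-electron reductants can aromatise it with loss of a C1' substituent, nucleophiles can add at C2'/C6');
- the C7 ester, which is benzylic and para to the C4 methoxy group and so ionises easily;
- the acetate itself towards base.

The difficulty is to make the congested quaternary C1' beside a fully substituted, electron-rich arene while a stereotriad on a medium ring stays intact. The strategy rests on the symmetry of ring C. C3'–C4'–C5' with their two methoxy groups are the skeleton of a 1,3-dimethoxy ketone, C6' is one methylene, and C2' can be a formyl carbon on C1' of a preformed ring B. Ring C can therefore be annulated onto ring B with no stereochemical demand at C1'.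

## Retrosynthetic reasoning

Target 27 is the acetate of alcohol 26, and 26 is the desilylation product of 25. The ester goes on last because it would not survive the amine, enolate and amide-base conditions that build ring C. A tert-butyldimethylsilyl ether carries C7 through those steps.

Dienone 25 is taken back to mono-enone 23 by removing the C5'=C6' double bond, by way of silyl enol ether 24. This opens ring C to an annulation, since 23 is a 4,4-disubstituted 2-methoxycyclohexenone with one more methoxy group at C5'. The forward dehydrogenation has no regiochemical choice, because C5' is the only enolisable position of 23. The two extra stereocentres of 23 (C1', C5') disappear when ring C becomes symmetric.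

In 23 the bonds C1'–C6' and C2'–C3' are cut. This gives α-aryl aldehyde 15, whose formyl carbon becomes C2', and enone 20, which supplies C6', C5', C4' and C3' with both methoxy groups in place. The cut is made here because C1' then arises as the α-carbon of an aldehyde activated by both the formyl and the aryl group, a nucleophile well suited to forming quaternary centres by conjugate addition. The ring closure that follows can go only one way. The forward reaction must achieve a conjugate addition and an aldol condensation in one operation (Robinson annulation).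

Enone 20 is at once an enol ether and a vinyl ketone and would not keep. It is traced to ammonium salt 18, from which base releases it in the flask. Salt 18 comes from amine 17, and 17 from the symmetric ketone 16 by aminomethylation at one of its two equivalent α-carbons.

Aldehyde 15 is opened at the bond between C1' and aryl C2, giving open-chain bromo aldehyde 14. This bond is chosen over C7–C8 or aryl C1–C7 because it leaves the stereotriad in an acyclic chain that can be built from simple pieces. The forward reaction, a palladium-catalysed arylation of the aldehyde α-carbon, closes ring B and creates the formyl-bearing C1' together. The configuration at C1' does not matter, since the annulation erases it.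

Compound 14 is simplified by functional-group changes. Its formyl group is the cleavage product of the terminal alkene of 13. The bromine of 13 comes from electrophilic substitution of 12 at one of two equivalent free arene positions, and 12 is the silyl ether of 11. Bromine is introduced late so that no ortho-bromo aryl metal is needed, and the alkene masks the aldehyde through the organometallic steps.

Alcohol 11 is cut at the aryl C1–C7 bond into aldehyde 7 and aryl bromide 8, used as aryl metal 9 and then 10. Addition of a carbon nucleophile to an α-methyl aldehyde follows the Felkin–Anh model and so gives the required 7,8-syn relation from the C8 centre. The reverse polarity, reduction of an aryl ketone, would favour the 7,8-anti isomer.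

Aldehyde 7 goes back through alcohol 6 and silyl ether 5 to iodide 4, where the C7'–C1' bond is cut (primary iodide plus an allyl nucleophile). Iodide 4 comes from mono-silyl ether 3 of diol 2, and 2 from diacid 1, which already holds C8 and C8' with both methyl groups in the correct absolute configuration. Because 1 and 2 are C2-symmetric, telling the two ends apart needs only mono-functionalisation, not site selectivity.

## Alternatives that were turned down

Alternative 1: The disconnection is at C7–C8 and C8'–C7', with C8 and C8' taken from C4 and C3 of the chiral butenolide A2.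
- Key step: the lithium anion of aryl dithiane A3 adds to C4 of A2 anti to the menthyloxy group, and the lactone enolate is alkylated by benzyl chloromethyl ether A4 anti to the new substituent, giving trans,trans lactone A1 in one flask.
- For it: three components are joined in one operation, and the five-membered ring makes both anti relationships highly predictable. Chirality comes from an inexpensive auxiliary rather than from enantiopure acid 1; on availability of the chiral starting material this alternative is stronger.
- Against it: the carbons that must become the C8 and C8' methyl groups are the acetal carbon and the carbonyl carbon of the lactone. Both must be reduced to the alcohol level, activated and reduced again. The dithiane must be unmasked and the C7 ketone reduced with a facial sense that nothing in A1 fixes. The benzyl ether at C7' must be removed beside a benzylic C7–O bond before chain extension can start. No ring of the target is formed.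
- Comparison: A1 is estimated to be eight to ten steps from the stage of 12, which the chosen route reaches in eight steps with the methyl groups present from the start. The chosen route gives up the cheaper chirality source but spends nearly every step on a bond that stays in the target.

Alternative 2: The disconnection is at the C8–CH3 and C8'–CH3 bonds. Both methyl carbons arrive as the two CH2 termini of the parent thiocarbonyl ylide A7.
- Key step: A7 adds across the E double bond of enoate A6 to give thiolane A5; desulfurisation then reveals the two methyl groups.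
- For it: the cycloaddition is suprafacial on the alkene, so the E geometry is copied reliably into the trans (8,8'-syn) pair. C7 can be set beforehand by a reagent-controlled asymmetric reaction, which is firmer than the substrate-controlled addition of step 7. A6 is a few steps from simple aromatic feedstock, and the ester marks C7' for extension.
- Against it: the absolute configuration of C8 and C8' depends on 1,2-induction from the allylic silyloxy centre in a very exothermic cycloaddition with an early transition state. The competing conformations of the allylic system are close in energy, so neither the level nor the sense of induction (7,8-syn is needed) is secured. Desulfurisation over nickel threatens the benzylic C7–O bond of an electron-rich arene. The ester must still be reduced and lengthened by two carbons, as from 4 in the chosen route.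
- Comparison: the step count to the stage of 12 is similar. The chosen route gives up reagent control at C7 but takes C8 and C8' as a fixed unit, so one centre rather than two depends on induction.

Alternative 3: The disconnection is at C7–C8 as the last skeletal bond, with ring C already in place.
- Key step: the allylic bromide of aldehyde A9 is converted by a catalytic divalent chromium–chiral ligand system into an allylchromium species. This attacks the aryl aldehyde through its γ-carbon C8, closing ring B and giving homoallylic alcohol A8 with C7 and C8 set and an exocyclic methylene at C8'.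
- For it: this is the most convergent plan, with the shortest endgame (hydrogenation of the C8' methylene, acetylation). No protecting group is needed at C7, ring C is never dehydrogenated late, and a catalyst sets two stereocentres. On convergence and on steps after the key step it is stronger than the chosen route.
- Against it: γ-substituted allylchromium reagents add to aldehydes with an inherent anti preference, whereas the target needs 7,8-syn, so ligand and tether would have to overturn the normal sense in a seven-membered closure. The one-electron reductant meets a cross-conjugated dienone whose ketyl can aromatise by expelling the allylic C7' substituent from C1'. The chromium alkoxide at C7 lies within reach of C2'/C6'. The final hydrogenation must pick one 1,1-disubstituted alkene out of three C=C bonds and set C8' by substrate control on a flexible ring. A9 itself, with quaternary C1' between an ortho-formyl arene and the dienone, is demanding to make.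
- Comparison: the chosen route is longer after its key step, but it keeps the dienone away from all reducing and organometallic reagents, fixes C8 and C8' from the outset and asks no stereocontrol of its ring-forming steps.

Key step: step 14

Assumption: acid 1 is bought enantiopure (otherwise the racemic trans acid is resolved as a chiral amine salt before step 1); C1' and C5' are carried as epimer mixtures because step 16 removes both.

## Route

Step 1
Reactants: 1 (2S,3S)-2,3-dimethylsuccinic acid
Product: 2 (2S,3S)-2,3-dimethylbutane-1,4-diol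
Conditions: LiAlH4, THF, 0 °C → reflux; aqueous work-up
Reagents that add atoms: none
Why: Hydride reduction of both carboxylic acids to primary alcohols; the carboxylate intermediates are not enolised, so C8 and C8' keep the configuration of 1.

Step 2
Reactants: 2 (2S,3S)-2,3-dimethylbutane-1,4-diol
Product: 3 (2S,3S)-4-[(tert-butyldimethylsilyl)oxy]-2,3-dimethylbutan-1-ol
Conditions: NaH (1 equiv), THF, 0 °C → rt; then TBSCl (1 equiv)
Reagents that add atoms: tert-butyldimethylsilyl chloride (TBSCl), CC(C)(C)[Si](C)(C)Cl
Why: Mono-silylation of a symmetric diol through its sparingly soluble monosodium alkoxide (O-silylation); the two hydroxyl groups are homotopic, so only the degree of silylation, not the site, has to be controlled.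

Step 3
Reactants: 3 (2S,3S)-4-[(tert-butyldimethylsilyl)oxy]-2,3-dimethylbutan-1-ol
Product: 4 tert-butyl{[(2S,3S)-4-iodo-2,3-dimethylbutyl]oxy}dimethylsilane
Conditions: I2, PPh3, imidazole, CH2Cl2, 0 °C → rt
Reagents that add atoms: iodine, [I][I]
Why: Appel-type iodination; iodide displaces the alkoxyphosphonium group by SN2 at the primary carbon, imidazole buffers the acid, and the silyl ether and both stereocentres are untouched.

Step 4
Reactants: 4 tert-butyl{[(2S,3S)-4-iodo-2,3-dimethylbutyl]oxy}dimethylsilane
Product: 5 tert-butyl{[(2S,3R)-2,3-dimethylhept-6-en-1-yl]oxy}dimethylsilane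
Conditions: allylMgBr, CuI (10 mol %), THF, −30 → 0 °C
Reagents that add atoms: allylmagnesium bromide, C=CC[Mg]Br
Why: CuI-catalysed cross-coupling of an allyl Grignard reagent with a primary alkyl iodide; it forms the C7'–C1' bond and brings in the terminal alkene that later becomes the formyl group.

Step 5
Reactants: 5 tert-butyl{[(2S,3R)-2,3-dimethylhept-6-en-1-yl]oxy}dimethylsilane
Product: 6 (2S,3R)-2,3-dimethylhept-6-en-1-ol
Conditions: Bu4NF, THF, rt
Reagents that add atoms: none
Why: Fluoride-induced cleavage of the primary silyl ether; nothing else in 5 reacts with fluoride.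

Step 6
Reactants: 6 (2S,3R)-2,3-dimethylhept-6-en-1-ol
Product: 7 (2S,3R)-2,3-dimethylhept-6-enal
Conditions: Dess–Martin periodinane, pyridine, CH2Cl2, 0 °C → rt; used crude
Reagents that add atoms: none
Why: Dess–Martin oxidation under buffered, non-enolising conditions keeps the α-stereocentre C8 intact; 7 is taken on at once without purification.

Step 7
Reactants: 8 5-bromo-1,2,3-trimethoxybenzene; 7 (2S,3R)-2,3-dimethylhept-6-enal
Product: 11 (1R,2S,3R)-2,3-dimethyl-1-(3,4,5-trimethoxyphenyl)hept-6-en-1-ol, via 3,4,5-trimethoxyphenyllithium 9 (not isolated), via triisopropoxy(3,4,5-trimethoxyphenyl)titanium 10 (not isolated)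
Conditions: 8, n-BuLi, THF, −78 °C; ClTi(OiPr)3, −78 → −40 °C; then 7, −40 → 0 °C
Reagents that add atoms: none
Why: Bromine–lithium exchange gives 9 and transmetallation gives the non-basic aryltitanium 10, which adds to the aldehyde without enolising it; Felkin–Anh control (attack anti to the sec-alkyl group on C8, past the hydrogen) should favour the 7,8-syn, that is (1R), alcohol, and the minor C7 epimer is to be removed by chromatography.

Step 8
Reactants: 11 (1R,2S,3R)-2,3-dimethyl-1-(3,4,5-trimethoxyphenyl)hept-6-en-1-ol
Product: 12 tert-butyl{[(1R,2S,3R)-2,3-dimethyl-1-(3,4,5-trimethoxyphenyl)hept-6-en-1-yl]oxy}dimethylsilane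
Conditions: TBSOTf, 2,6-lutidine, CH2Cl2, −78 → 0 °C
Reagents that add atoms: tert-butyldimethylsilyl trifluoromethanesulfonate (TBSOTf), CC(C)(C)[Si](C)(C)OS(=O)(=O)C(F)(F)F
Why: O-Silylation of a hindered secondary benzylic alcohol with a silyl triflate; the excess hindered base prevents acid-induced ionisation at C7.

Step 9
Reactants: 12 tert-butyl{[(1R,2S,3R)-2,3-dimethyl-1-(3,4,5-trimethoxyphenyl)hept-6-en-1-yl]oxy}dimethylsilane
Product: 13 {[(1R,2S,3R)-1-(2-bromo-3,4,5-trimethoxyphenyl)-2,3-dimethylhept-6-en-1-yl]oxy}(tert-butyl)dimethylsilane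
Conditions: NBS (1 equiv), MeCN, 0 °C, dark
Reagents that add atoms: N-bromosuccinimide (NBS), O=C1CCC(=O)N1Br
Why: Electrophilic aromatic bromination; the two free arene positions are equivalent and activated ortho and para by methoxy groups, so substitution there should be far faster than any reaction of NBS with the isolated alkene, and one equivalent limits it to mono-bromination.

Step 10
Reactants: 13 {[(1R,2S,3R)-1-(2-bromo-3,4,5-trimethoxyphenyl)-2,3-dimethylhept-6-en-1-yl]oxy}(tert-butyl)dimethylsilane
Product: 14 (4R,5S,6R)-6-(2-bromo-3,4,5-trimethoxyphenyl)-6-[(tert-butyldimethylsilyl)oxy]-4,5-dimethylhexanal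
Conditions: OsO4 (cat.), NaIO4, 2,6-lutidine, dioxane/H2O, rt
Reagents that add atoms: osmium tetroxide, O=[Os](=O)(=O)=O (transfers the oxygen of the new formyl group; regenerated by sodium periodate, [Na+].[O-][I](=O)(=O)=O)
Why: Lemieux–Johnson cleavage (dihydroxylation of the terminal alkene, then glycol cleavage); 2,6-lutidine keeps the medium neutral for the silyl ether and suppresses over-oxidation, and the arene and the C–Br bond are inert.

Step 11
Reactants: 14 (4R,5S,6R)-6-(2-bromo-3,4,5-trimethoxyphenyl)-6-[(tert-butyldimethylsilyl)oxy]-4,5-dimethylhexanal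
Product: 15 (7R,8S,9R)-9-[(tert-butyldimethylsilyl)oxy]-2,3,4-trimethoxy-7,8-dimethyl-6,7,8,9-tetrahydro-5H-benzo[7]annulene-5-carbaldehyde (both C5 epimers; C5 is C1')
Conditions: Pd(OAc)2 (10 mol %), rac-BINAP, Cs2CO3, dioxane, 90 °C, high dilution, slow addition of 14, argon
Reagents that add atoms: none
Why: Palladium-catalysed intramolecular α-arylation of an aldehyde: oxidative addition of the C–Br bond to zerovalent palladium, enolisation by Cs2CO3 and reductive elimination from the palladium enolate form the aryl C2–C1' bond and close ring B, while dilution holds back intermolecular aldol condensation. The new centre C1' is uncontrolled, which is harmless because step 14 makes it trigonal.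

Step 12
Reactants: 16 1,3-dimethoxypropan-2-one
Product: 17 4-(dimethylamino)-1,3-dimethoxybutan-2-one (racemic)
Conditions: (CH2=NMe2)I, 16 in excess, MeCN, 40 °C; aq. NaHCO3
Reagents that add atoms: N,N-dimethylmethyleneiminium iodide (Eschenmoser's salt), C=[N+](C)C.[I-]
Why: Mannich reaction of the enol of 16 with a preformed iminium salt; the two α-methylene groups of 16 are equivalent and the excess of 16 limits the reaction to one aminomethylation.

Step 13
Reactants: 17 4-(dimethylamino)-1,3-dimethoxybutan-2-one
Product: 18 2,4-dimethoxy-N,N,N-trimethyl-3-oxobutan-1-aminium iodide (racemic)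
Conditions: MeI, Et2O, 0 °C → rt
Reagents that add atoms: iodomethane, CI
Why: Menshutkin quaternisation of the tertiary amine; the trimethylammonium group is the leaving group that lets mild base release enone 20 in step 14.

Step 14
Reactants: 15 (7R,8S,9R)-9-[(tert-butyldimethylsilyl)oxy]-2,3,4-trimethoxy-7,8-dimethyl-6,7,8,9-tetrahydro-5H-benzo[7]annulene-5-carbaldehyde; 18 2,4-dimethoxy-N,N,N-trimethyl-3-oxobutan-1-aminium iodide
Product: 23 (7R,8S,9R)-9-[(tert-butyldimethylsilyl)oxy]-2,3,3',4,5'-pentamethoxy-7,8-dimethyl-6,7,8,9-tetrahydrospiro[benzo[7]annulene-5,1'-cyclohex[2]en]-4'-one (epimers at C1' and C5'), via pyrrolidine enamine 19 (not isolated), via 1,3-dimethoxybut-3-en-2-one 20 (not isolated), via keto aldehyde 21 (not isolated), via ketol 22 (not isolated)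
Conditions: pyrrolidine, 4 Å MS, PhMe, 50 °C; then 18 (excess), i-Pr2NEt, MeCN, 0 °C → rt; then AcOH/NaOAc, H2O, 70 °C
Reagents that add atoms: none
Why: Pyrrolidine condenses with 15 to enamine 19, in which both C1' epimers merge into one trigonal carbon, while i-Pr2NEt releases enone 20 from 18 by E1cB loss of trimethylamine, so the polymerisable acceptor never accumulates. Enamine 19 attacks the unsubstituted terminus C6' of 20 through C1' (Stork enamine Michael addition), forming the C1'–C6' bond and the quaternary centre, and buffered hydrolysis frees keto aldehyde 21. Since C1' now has no hydrogen, 21 can enolise only in its ketone half, and only C3' can reach the formyl carbon through a six-membered transition state (6-enolendo-exo-trig aldol addition to ketol 22, whereas attack from C5' would give a cyclobutane); loss of water then conjugates C2'=C3' with C4'=O and gives 23. The closest known reaction is the Robinson annulation of α-aryl α-alkyl aldehydes or their enamines with simple vinyl ketones to 4,4-disubstituted cyclohexenones; the only change is that the vinyl ketone carries a methoxy group on each α-carbon. Two stereocentres arise, C1' and C5'; neither is controlled and neither needs to be, because C5' becomes trigonal and C1' stops being stereogenic when ring C is made symmetric in step 16. The step needs C- over N-alkylation of 19 and 1,4- over 1,2-addition: N-alkylation is reversible and C-alkylation is not, and the terminal CH2 of 20 is its only unhindered electrophilic site. The α-methoxy group makes 20 a weaker acceptor than an unsubstituted vinyl ketone, which is why it is set free slowly in the presence of the nucleophile; the C7 silyl ether and C8/C8' lie outside the reacting system, and the acetate buffer is too mild to ionise C7.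

Step 15
Reactants: 23 (7R,8S,9R)-9-[(tert-butyldimethylsilyl)oxy]-2,3,3',4,5'-pentamethoxy-7,8-dimethyl-6,7,8,9-tetrahydrospiro[benzo[7]annulene-5,1'-cyclohex[2]en]-4'-one
Product: 24 tert-butyl{[(7R,8S,9R)-2,3,3',4,5'-pentamethoxy-7,8-dimethyl-4'-[(trimethylsilyl)oxy]-6,7,8,9-tetrahydrospiro[benzo[7]annulene-5,1'-cyclohexa[2,4]dien]-9-yl]oxy}dimethylsilane (C1' epimers)
Conditions: LiN(SiMe3)2, THF, −78 °C; Me3SiCl, Et3N, −78 → 0 °C; used crude
Reagents that add atoms: chlorotrimethylsilane, C[Si](C)(C)Cl
Why: Kinetic enolate formation and O-silylation; C5'–H is the only acidic hydrogen next to the carbonyl (C3' is trigonal and the γ-position C1' is quaternary), so 24 is the only possible silyl enol ether.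

Step 16
Reactants: 24 tert-butyl{[(7R,8S,9R)-2,3,3',4,5'-pentamethoxy-7,8-dimethyl-4'-[(trimethylsilyl)oxy]-6,7,8,9-tetrahydrospiro[benzo[7]annulene-5,1'-cyclohexa[2,4]dien]-9-yl]oxy}dimethylsilane
Product: 25 (7R,8S,9R)-9-[(tert-butyldimethylsilyl)oxy]-2,3,3',4,5'-pentamethoxy-7,8-dimethyl-6,7,8,9-tetrahydrospiro[benzo[7]annulene-5,1'-cyclohexa[2,5]dien]-4'-one
Conditions: Pd(OAc)2 (1.1 equiv), MeCN, rt
Reagents that add atoms: none
Why: Saegusa–Ito oxidation: divalent palladium attacks the enol ether at C5' to give a palladium enolate, and β-hydride elimination from C6' (the only β-hydrogens) forms the C5'=C6' bond; ring C becomes symmetric, so all epimers of 23/24 converge on the single dienone 25.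

Step 17
Reactants: 25 (7R,8S,9R)-9-[(tert-butyldimethylsilyl)oxy]-2,3,3',4,5'-pentamethoxy-7,8-dimethyl-6,7,8,9-tetrahydrospiro[benzo[7]annulene-5,1'-cyclohexa[2,5]dien]-4'-one
Product: 26 (7R,8S,9R)-9-hydroxy-2,3,3',4,5'-pentamethoxy-7,8-dimethyl-6,7,8,9-tetrahydrospiro[benzo[7]annulene-5,1'-cyclohexa[2,5]dien]-4'-one
Conditions: HF·pyridine, pyridine, THF, 0 °C → rt
Reagents that add atoms: none
Why: Fluoride cleavage of the secondary silyl ether under pyridine buffering, which avoids a free alkoxide next to the dienone (conjugate addition at C2'/C6') and avoids acid strong enough to ionise C7 or rearrange the dienone.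

Step 18
Reactants: 26 (7R,8S,9R)-9-hydroxy-2,3,3',4,5'-pentamethoxy-7,8-dimethyl-6,7,8,9-tetrahydrospiro[benzo[7]annulene-5,1'-cyclohexa[2,5]dien]-4'-one
Product: 27 (7R,8S,9R)-2,3,3',4,5'-pentamethoxy-7,8-dimethyl-4'-oxo-6,7,8,9-tetrahydrospiro[benzo[7]annulene-5,1'-cyclohexa[2,5]dien]-9-yl acetate (CNP0143674.1)
Conditions: Ac2O, Et3N, 4-(dimethylamino)pyridine (cat.), CH2Cl2, 0 °C → rt
Reagents that add atoms: acetic anhydride, CC(=O)OC(C)=O
Why: Acylation with nucleophilic catalysis by 4-(dimethylamino)pyridine; the C7–O bond is not broken, so the (R) configuration is retained.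

## Compound list

1 | (2S,3S)-2,3-dimethylsuccinic acid | OC(=O)[C@@H](C)[C@H](C)C(O)=O | starting material
2 | (2S,3S)-2,3-dimethylbutane-1,4-diol | OC[C@@H](C)[C@H](C)CO | intermediate
3 | (2S,3S)-4-[(tert-butyldimethylsilyl)oxy]-2,3-dimethylbutan-1-ol | OC[C@@H](C)[C@H](C)CO[Si](C)(C)C(C)(C)C | intermediate
4 | tert-butyl{[(2S,3S)-4-iodo-2,3-dimethylbutyl]oxy}dimethylsilane | IC[C@@H](C)[C@H](C)CO[Si](C)(C)C(C)(C)C | intermediate
5 | tert-butyl{[(2S,3R)-2,3-dimethylhept-6-en-1-yl]oxy}dimethylsilane | C=CCC[C@@H](C)[C@H](C)CO[Si](C)(C)C(C)(C)C | intermediate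
6 | (2S,3R)-2,3-dimethylhept-6-en-1-ol | C=CCC[C@@H](C)[C@H](C)CO | intermediate
7 | (2S,3R)-2,3-dimethylhept-6-enal | C=CCC[C@@H](C)[C@H](C)C=O | intermediate
8 | 5-bromo-1,2,3-trimethoxybenzene | COc1cc(Br)cc(OC)c1OC | starting material
9 | 3,4,5-trimethoxyphenyllithium | COc1cc([Li])cc(OC)c1OC | intermediate
10 | triisopropoxy(3,4,5-trimethoxyphenyl)titanium | COc1cc(cc(OC)c1OC)[Ti](OC(C)C)(OC(C)C)OC(C)C | intermediate
11 | (1R,2S,3R)-2,3-dimethyl-1-(3,4,5-trimethoxyphenyl)hept-6-en-1-ol | C=CCC[C@@H](C)[C@H](C)[C@@H](O)c1cc(OC)c(OC)c(OC)c1 | intermediate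
12 | tert-butyl{[(1R,2S,3R)-2,3-dimethyl-1-(3,4,5-trimethoxyphenyl)hept-6-en-1-yl]oxy}dimethylsilane | C=CCC[C@@H](C)[C@H](C)[C@@H](O[Si](C)(C)C(C)(C)C)c1cc(OC)c(OC)c(OC)c1 | intermediate
13 | {[(1R,2S,3R)-1-(2-bromo-3,4,5-trimethoxyphenyl)-2,3-dimethylhept-6-en-1-yl]oxy}(tert-butyl)dimethylsilane | C=CCC[C@@H](C)[C@H](C)[C@@H](O[Si](C)(C)C(C)(C)C)c1cc(OC)c(OC)c(OC)c1Br | intermediate
14 | (4R,5S,6R)-6-(2-bromo-3,4,5-trimethoxyphenyl)-6-[(tert-butyldimethylsilyl)oxy]-4,5-dimethylhexanal | O=CCC[C@@H](C)[C@H](C)[C@@H](O[Si](C)(C)C(C)(C)C)c1cc(OC)c(OC)c(OC)c1Br | intermediate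
15 | (7R,8S,9R)-9-[(tert-butyldimethylsilyl)oxy]-2,3,4-trimethoxy-7,8-dimethyl-6,7,8,9-tetrahydro-5H-benzo[7]annulene-5-carbaldehyde (C5 epimers) | O=CC1C[C@@H](C)[C@H](C)[C@@H](O[Si](C)(C)C(C)(C)C)c2cc(OC)c(OC)c(OC)c12 | intermediate
16 | 1,3-dimethoxypropan-2-one | COCC(=O)COC | starting material
17 | 4-(dimethylamino)-1,3-dimethoxybutan-2-one (racemic) | COCC(=O)C(OC)CN(C)C | intermediate
18 | 2,4-dimethoxy-N,N,N-trimethyl-3-oxobutan-1-aminium iodide (racemic) | COCC(=O)C(OC)C[N+](C)(C)C.[I-] | intermediate
19 | 1-{[(7R,8S,9R)-9-[(tert-butyldimethylsilyl)oxy]-2,3,4-trimethoxy-7,8-dimethyl-6,7,8,9-tetrahydro-5H-benzo[7]annulen-5-ylidene]methyl}pyrrolidine (E/Z unassigned) | C(=C1C[C@@H](C)[C@H](C)[C@@H](O[Si](C)(C)C(C)(C)C)c2cc(OC)c(OC)c(OC)c12)N1CCCC1 | intermediate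
20 | 1,3-dimethoxybut-3-en-2-one | COCC(=O)C(=C)OC | intermediate
21 | (7R,8S,9R)-9-[(tert-butyldimethylsilyl)oxy]-5-(2,4-dimethoxy-3-oxobutyl)-2,3,4-trimethoxy-7,8-dimethyl-6,7,8,9-tetrahydro-5H-benzo[7]annulene-5-carbaldehyde (epimer mixture) | O=CC1(CC(OC)C(=O)COC)C[C@@H](C)[C@H](C)[C@@H](O[Si](C)(C)C(C)(C)C)c2cc(OC)c(OC)c(OC)c12 | intermediate
22 | (7R,8S,9R)-9-[(tert-butyldimethylsilyl)oxy]-2'-hydroxy-2,3,3',4,5'-pentamethoxy-7,8-dimethyl-6,7,8,9-tetrahydrospiro[benzo[7]annulene-5,1'-cyclohexan]-4'-one (epimer mixture) | COC1C(O)C2(CC(OC)C1=O)C[C@@H](C)[C@H](C)[C@@H](O[Si](C)(C)C(C)(C)C)c1cc(OC)c(OC)c(OC)c12 | intermediate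
23 | (7R,8S,9R)-9-[(tert-butyldimethylsilyl)oxy]-2,3,3',4,5'-pentamethoxy-7,8-dimethyl-6,7,8,9-tetrahydrospiro[benzo[7]annulene-5,1'-cyclohex[2]en]-4'-one (C1' and C5' epimers) | COC1=CC2(CC(OC)C1=O)C[C@@H](C)[C@H](C)[C@@H](O[Si](C)(C)C(C)(C)C)c1cc(OC)c(OC)c(OC)c12 | intermediate
24 | tert-butyl{[(7R,8S,9R)-2,3,3',4,5'-pentamethoxy-7,8-dimethyl-4'-[(trimethylsilyl)oxy]-6,7,8,9-tetrahydrospiro[benzo[7]annulene-5,1'-cyclohexa[2,4]dien]-9-yl]oxy}dimethylsilane (C1' epimers) | COC1=CC2(CC(OC)=C1O[Si](C)(C)C)C[C@@H](C)[C@H](C)[C@@H](O[Si](C)(C)C(C)(C)C)c1cc(OC)c(OC)c(OC)c12 | intermediate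
25 | (7R,8S,9R)-9-[(tert-butyldimethylsilyl)oxy]-2,3,3',4,5'-pentamethoxy-7,8-dimethyl-6,7,8,9-tetrahydrospiro[benzo[7]annulene-5,1'-cyclohexa[2,5]dien]-4'-one | COC1=CC2(C=C(OC)C1=O)C[C@@H](C)[C@H](C)[C@@H](O[Si](C)(C)C(C)(C)C)c1cc(OC)c(OC)c(OC)c12 | intermediate
26 | (7R,8S,9R)-9-hydroxy-2,3,3',4,5'-pentamethoxy-7,8-dimethyl-6,7,8,9-tetrahydrospiro[benzo[7]annulene-5,1'-cyclohexa[2,5]dien]-4'-one | COC1=CC2(C=C(OC)C1=O)C[C@@H](C)[C@H](C)[C@@H](O)c1cc(OC)c(OC)c(OC)c12 | intermediate
27 | (7R,8S,9R)-2,3,3',4,5'-pentamethoxy-7,8-dimethyl-4'-oxo-6,7,8,9-tetrahydrospiro[benzo[7]annulene-5,1'-cyclohexa[2,5]dien]-9-yl acetate | COC1=CC2(C=C(OC)C1=O)C[C@@H](C)[C@H](C)[C@@H](OC(C)=O)c1cc(OC)c(OC)c(OC)c12 | target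

## Step count and least certain steps

Total step count: 18. Longest linear sequence: 16 (steps 1–11 and 14–18); steps 12 and 13 are a two-step side branch.

**Step 14 (key step).** The most likely failure is that conjugate addition does not keep pace with decay of the acceptor. The methoxy group on the α-carbon of 20 donates into the very carbon (C6') that must be attacked, and C1' of 19 is shielded by the C3 methoxy group and ring B. Reversible N-alkylation, amine addition to 20 and oligomerisation of 20 may therefore outrun C–C bond formation. A retro-Michael reaction of 21 during the buffered heating is a second drain.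

Fallback: set out from 15 and run the same annulation with the more electrophilic, unsubstituted vinyl partner 1-methoxybut-3-en-2-one, which should give the spiro 2-methoxycyclohexenone F1. Enolisation of F1 with LiN(SiMe3)2 and oxidation with 2-(phenylsulfonyl)-3-phenyloxaziridine would give the α'-hydroxy ketone F2. Dess–Martin oxidation of F2 leads to a 1,2-diketone that should rest as the diosphenol F3. O-Methylation of F3 (MeI, K2CO3, acetone) comes back to the route at 25, bypassing 23 and 24. This brings in the second ring C oxygen by oxidation instead of carrying it on the acceptor.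

**Step 11.** Base-induced self-condensation of the unbranched aldehyde and protodebromination may outpace oxidative addition into the doubly ortho-substituted, electron-rich C–Br bond, and the closure is a seven-membered one.

Fallback: set out from 14 and silylate it (TBSOTf, Et3N) to the silyl enol ether F4, which cannot undergo aldol chemistry. An intramolecular Heck reaction (Pd(OAc)2, PPh3, Et3N, MeCN, 80 °C) should carbopalladate the enol ether in the 7-exo mode, with the aryl group going to C1', and β-hydride elimination would give the exocyclic silyl enol ether F5. Methanolysis of F5 (K2CO3, MeOH, 0 °C) comes back to the route at 15.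

**Step 7.** Facial selectivity may be insufficient. Felkin–Anh control by a methyl against a sec-alkyl group on C8 is only moderate, the C8' centre may erode it, and the epimers may be hard to separate.

Fallback: set out from 11 as obtained, mixed with its C7 epimer, the (1S) alcohol F6. Oxidise the mixture (Dess–Martin periodinane) to the aryl ketone F7 and reduce it under reagent control with BH3·SMe2 and the 5,5-diphenyl-2-methyl-3,4-propano-1,3,2-oxazaborolidine antipode that gives the (1R) alcohol (Corey–Bakshi–Shibata reduction, aryl as the large group). This is expected to prevail against the substrate bias and comes back at 11.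

**Step 16.** The very electron-rich, tetrasubstituted silyl enol ether 24 may undergo protodesilylation back to 23, or palladation at the hindered, methoxy-bearing C5' may be slow.

Fallback: set out from 23, form the lithium enolate (LiN(SiMe3)2) and trap it with PhSeCl to give the α-phenylselanyl ketone F8. Oxidation with H2O2 and syn-elimination of the selenoxide, which can only go towards C6', comes back at 25.

**Step 17.** Ring C or the C7 centre may be lost during desilylation. A C7 alkoxide can add to C2'/C6' of the dienone through a six-membered transition state, and acid strong enough to cleave a sluggish secondary silyl ether may ionise C7 or rearrange the dienone.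

Fallback: exchange silyl for acetyl before the dienone exists. Set out from 23 and desilylate it (Bu4NF/AcOH, or mild acid, which the mono-enone tolerates because it has no dienone–phenol pathway) to the enone alcohol F9. Acetylate F9 to the enone acetate F10. Soft enolisation (Me3SiOTf, Et3N), which leaves the acetate alone, would give the silyl enol ether F11, and Pd(OAc)2 then comes back to the route at 27.

## Further compounds

F1 | step 14 | (7R,8S,9R)-9-[(tert-butyldimethylsilyl)oxy]-2,3,3',4-tetramethoxy-7,8-dimethyl-6,7,8,9-tetrahydrospiro[benzo[7]annulene-5,1'-cyclohex[2]en]-4'-one (C1' epimers) | COC1=CC2(CCC1=O)C[C@@H](C)[C@H](C)[C@@H](O[Si](C)(C)C(C)(C)C)c1cc(OC)c(OC)c(OC)c12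
F2 | step 14 | (7R,8S,9R)-9-[(tert-butyldimethylsilyl)oxy]-5'-hydroxy-2,3,3',4-tetramethoxy-7,8-dimethyl-6,7,8,9-tetrahydrospiro[benzo[7]annulene-5,1'-cyclohex[2]en]-4'-one (epimer mixture) | COC1=CC2(CC(O)C1=O)C[C@@H](C)[C@H](C)[C@@H](O[Si](C)(C)C(C)(C)C)c1cc(OC)c(OC)c(OC)c12
F3 | step 14 | (7R,8S,9R)-9-[(tert-butyldimethylsilyl)oxy]-5'-hydroxy-2,3,3',4-tetramethoxy-7,8-dimethyl-6,7,8,9-tetrahydrospiro[benzo[7]annulene-5,1'-cyclohexa[2,5]dien]-4'-one | COC1=CC2(C=C(O)C1=O)C[C@@H](C)[C@H](C)[C@@H](O[Si](C)(C)C(C)(C)C)c1cc(OC)c(OC)c(OC)c12
F4 | step 11 | {[(1R,2S,3R)-1-(2-bromo-3,4,5-trimethoxyphenyl)-6-[(tert-butyldimethylsilyl)oxy]-2,3-dimethylhex-5-en-1-yl]oxy}(tert-butyl)dimethylsilane (E/Z unassigned) | CC(C)(C)[Si](C)(C)OC=CC[C@@H](C)[C@H](C)[C@@H](O[Si](C)(C)C(C)(C)C)c1cc(OC)c(OC)c(OC)c1Br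
F5 | step 11 | tert-butyl{[(7R,8S,9R)-9-[(tert-butyldimethylsilyl)oxy]-2,3,4-trimethoxy-7,8-dimethyl-6,7,8,9-tetrahydro-5H-benzo[7]annulen-5-ylidene]methoxy}dimethylsilane (E/Z unassigned) | CC(C)(C)[Si](C)(C)OC=C1C[C@@H](C)[C@H](C)[C@@H](O[Si](C)(C)C(C)(C)C)c2cc(OC)c(OC)c(OC)c12
F6 | step 7 | (1S,2S,3R)-2,3-dimethyl-1-(3,4,5-trimethoxyphenyl)hept-6-en-1-ol | C=CCC[C@@H](C)[C@H](C)[C@H](O)c1cc(OC)c(OC)c(OC)c1
F7 | step 7 | (2S,3R)-2,3-dimethyl-1-(3,4,5-trimethoxyphenyl)hept-6-en-1-one | C=CCC[C@@H](C)[C@H](C)C(=O)c1cc(OC)c(OC)c(OC)c1
F8 | step 16 | (7R,8S,9R)-9-[(tert-butyldimethylsilyl)oxy]-2,3,3',4,5'-pentamethoxy-7,8-dimethyl-5'-(phenylselanyl)-6,7,8,9-tetrahydrospiro[benzo[7]annulene-5,1'-cyclohex[2]en]-4'-one (epimer mixture) | COC1=CC2(CC(OC)([Se]c3ccccc3)C1=O)C[C@@H](C)[C@H](C)[C@@H](O[Si](C)(C)C(C)(C)C)c1cc(OC)c(OC)c(OC)c12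
F9 | step 17 | (7R,8S,9R)-9-hydroxy-2,3,3',4,5'-pentamethoxy-7,8-dimethyl-6,7,8,9-tetrahydrospiro[benzo[7]annulene-5,1'-cyclohex[2]en]-4'-one (C1' and C5' epimers) | COC1=CC2(CC(OC)C1=O)C[C@@H](C)[C@H](C)[C@@H](O)c1cc(OC)c(OC)c(OC)c12
F10 | step 17 | (7R,8S,9R)-2,3,3',4,5'-pentamethoxy-7,8-dimethyl-4'-oxo-6,7,8,9-tetrahydrospiro[benzo[7]annulene-5,1'-cyclohex[2]en]-9-yl acetate (C1' and C5' epimers) | COC1=CC2(CC(OC)C1=O)C[C@@H](C)[C@H](C)[C@@H](OC(C)=O)c1cc(OC)c(OC)c(OC)c12
F11 | step 17 | (7R,8S,9R)-2,3,3',4,5'-pentamethoxy-7,8-dimethyl-4'-[(trimethylsilyl)oxy]-6,7,8,9-tetrahydrospiro[benzo[7]annulene-5,1'-cyclohexa[2,4]dien]-9-yl acetate (C1' epimers) | COC1=CC2(CC(OC)=C1O[Si](C)(C)C)C[C@@H](C)[C@H](C)[C@@H](OC(C)=O)c1cc(OC)c(OC)c(OC)c12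
A1 | alternative 1 | trans,trans-3-(benzyloxymethyl)-5-menthyloxy-4-[2-(3,4,5-trimethoxyphenyl)-1,3-dithian-2-yl]dihydrofuran-2(3H)-one | c1ccccc1COC[C@H]1C(=O)O[C@@H](O[C@@H]2C[C@H](C)CC[C@H]2C(C)C)[C@@H]1C1(SCCCS1)c1cc(OC)c(OC)c(OC)c1
A2 | alternative 1 | (5R)-5-[(1R,2S,5R)-menthyloxy]furan-2(5H)-one | O=C1C=C[C@H](O[C@@H]2C[C@H](C)CC[C@H]2C(C)C)O1
A3 | alternative 1 | 2-(3,4,5-trimethoxyphenyl)-1,3-dithiane | COc1cc(cc(OC)c1OC)C1SCCCS1
A4 | alternative 1 | benzyl chloromethyl ether | ClCOCc1ccccc1
A5 | alternative 2 | methyl trans-4-{(R)-[(tert-butyldimethylsilyl)oxy](3,4,5-trimethoxyphenyl)methyl}thiolane-3-carboxylate | COC(=O)[C@H]1CSC[C@@H]1[C@@H](O[Si](C)(C)C(C)(C)C)c1cc(OC)c(OC)c(OC)c1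
A6 | alternative 2 | methyl (2E,4R)-4-[(tert-butyldimethylsilyl)oxy]-4-(3,4,5-trimethoxyphenyl)but-2-enoate | COC(=O)/C=C/[C@@H](O[Si](C)(C)C(C)(C)C)c1cc(OC)c(OC)c(OC)c1
A7 | alternative 2 | thioformaldehyde S-methylide (parent thiocarbonyl ylide) | C=[S+][CH2-]
A8 | alternative 3 | (8S,9R)-9-hydroxy-2,3,3',4,5'-pentamethoxy-8-methyl-7-methylidene-6,7,8,9-tetrahydrospiro[benzo[7]annulene-5,1'-cyclohexa[2,5]dien]-4'-one | COC1=CC2(C=C(OC)C1=O)CC(=C)[C@H](C)[C@@H](O)c1cc(OC)c(OC)c(OC)c12
A9 | alternative 3 | 2-{1-[2-(bromomethyl)but-2-en-1-yl]-3,5-dimethoxy-4-oxocyclohexa-2,5-dien-1-yl}-3,4,5-trimethoxybenzaldehyde (alkene geometry unassigned) | CC=C(CBr)CC1(C=C(OC)C(=O)C(OC)=C1)c1c(C=O)cc(OC)c(OC)c1OC
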